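How much left-handed product and left-handed substrate stand in the flask at 12 min, dosed with 0.800 equiv of coupling partner, when the earlier runs had less?

in all of them: left-handed substrate 0.50 M; right-handed substrate 0.50 M; free catalyst 5 mol%
- Saturday's: coupling partner 0.40 equiv (fed, over 2.0 min); run made earlier
- Monday's: coupling partner 0.60 equiv (fed, over 2.0 min); run made earlier
- flask: coupling partner 0.800 equiv (fed, over 2.0 min); time 12 min

| run | time / min | left-handed product / % | left-handed substrate / % |
|---|---|---|---|
| Saturday's | 0.500 | 0.7 | 46.9 |
| Saturday's | 1.00 | 0.7 | 46.3 |
| Saturday's | 1.50 | 2.4 | 45.3 |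
| Saturday's | 2.50 | 5.9 | 42.5 |
| Saturday's | 4.00 | 9.5 | 38.1 |
| Saturday's | 8.00 | 15.2 | 33.0 |
| Monday's | 0.500 | 0.3 | 47.1 |
| Monday's | 1.00 | 2.2 | 46.2 |
| Monday's | 1.50 | 3.9 | 44.4 |
| Monday's | 2.50 | 9.2 | 39.6 |
| Monday's | 4.00 | 14.0 | 33.6 |
| Monday's | 8.00 | 21.8 | 26.4 |

(readings scatter by 0.3 percentage points)

- concentration of left-handed product at 12 min, in M
- concentration of left-handed substrate at 12 min, in M

We work in logarithms. At 8.00 min, Saturday's 15.2% and Monday's 21.8% of left-handed product give a reading of 0.889 for the dose exponent, the slope of log [left-handed product] against log coupling partner dose at one time, with the other charges and the feed time held. Scaling from Monday's reading puts the flask at an estimated 28.2% at that time, and our low extreme lets the product stand still from there. Our high extreme runs Monday's time exponent, 0.639 from 4.00 min to 8.00 min, on to 12 min, giving 36.5%. We expect the flask between them, because Monday's time exponent still reads positive but is lower than the 0.893 read from 2.50 min to 4.00 min. Taking the midpoint in logarithms, we commit to 0.320 M of left-handed product. Monday's shortfall at 8.00 min of left-handed substrate plus left-handed product against the left-handed charge, 1.8 percentage points, taken as catalyst intermediate A, then leaves an estimated 0.162 M of left-handed substrate.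

The forecast, reckoned separately, says 0.31 M and 0.175 M: “the 8 min values of 15.2 and 21.8 extend sublinearly to about 27.5%”.

The flask gives 0.329 M of left-handed product and 0.154 M of left-handed substrate; the product lies above our low extreme and below our high one.

    coupling partner + catalyst intermediate B → free catalyst + right-handed product (k = 4.50 M⁻¹ min⁻¹)
    coupling partner + catalyst intermediate A → free catalyst + left-handed product (k = 12.0 M⁻¹ min⁻¹)
    free catalyst + right-handed substrate ⇌ catalyst intermediate B (K = 0.870 M⁻¹, k = 250 M⁻¹ min⁻¹)
    coupling partner ⇌ dormant form (K = 0.280, k = 0.0310 min⁻¹)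
    free catalyst + left-handed substrate ⇌ catalyst intermediate A (K = 22.0 M⁻¹, k = 57.0 M⁻¹ min⁻¹)

The flask has not come to rest at 12 min: the coupling partner, the limiting reagent here, still has 8.74% of its charge free, and the dormant form holds 0.0215 M. Left until 120 min, the flask reaches 0.382 M of left-handed product and 0.102 M of left-handed substrate, with the partner at 0%.

For the neighbour with 0.320 equiv of partner, the dose exponent scales the flask's result to 0.146 M. Computed, that neighbour gives 0.139 M.

(Readings and results stem from a simulated flask on assumed constants.)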